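Numbering: briarane numbering is used throughout. C1 and C10–C14 form the six-membered ring and C1–C10 the ten-membered ring. C15 is the methyl on C1, C16 the CH2O on C5, and C20 the methyl on C11. The lactone is C7–O–C19(=O)–C17(C18)–C8. β is the face of C15.

Assumption: the (1S)-acid gives a salt with the chosen enantiomer of 1-phenylethylamine that is sufficiently less soluble than its diastereomer to be separated by crystallisation.

## Retrosynthetic overview

1. The ten-membered ring is closed last, by diene–ene ring-closing metathesis at C5=C6.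
2. The γ-lactone (C8-OH, C17) comes from an intramolecular Reformatsky aldol of a C7 2-bromopropanoate onto a C8 ketone. The C7/C8 acyloin and the 11,12-epoxide come from one double epoxidation.
3. C8–C9 is made by thioester/stannane acyl coupling, with 1-methoxybutadiene serving as the C8 acyl anion, followed by Felkin reduction. C1–C2 is made by an aldol of an enol ether with a C2–C5/C16 dienal.
4. Ring A (C1, C9–C15, C20) is obtained by a Birch dearomatisation of 3-methoxy-2,6-dimethylbenzoic acid in which all four substituents direct the same way. One reduction delivers the C9 acyl group, the C1-nucleophilic C14 enol ether and the C11=C12 alkene.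
5. Order of rings: six-membered ring (from the arene), then epoxide, then γ-lactone, then ten-membered ring.

## Route

Step 1
Reactants: 1 3-methoxy-2-methylbenzoic acid
Product: 2 3-methoxy-2,6-dimethylbenzoic acid
Conditions: Pd(OAc)2 (10 mol %), MeB(OH)2, Ag2CO3, cat. benzoquinone, K2HPO4, t-BuOH, 100 °C
Reagents that add atoms: methylboronic acid, CB(O)O
Why: Carboxylate-directed Pd(II) ortho-C–H methylation, as known for o-toluic acids, has only one free ortho position (the future C11) to attack.

Step 2
Reactants: 2 3-methoxy-2,6-dimethylbenzoic acid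
Product: 4 (±)-3-methoxy-2,6-dimethylcyclohexa-2,5-diene-1-carboxylic acid, via dilithium dienediolate 3 (not isolated)
Conditions: Li, NH3(l)/THF, t-BuOH (1 equiv), −78 °C; solid NH4Cl
Reagents that add atoms: none
Why: In this Birch reduction the carboxylate directs reduction to the ipso and para carbons (C10/C13) while OMe and both methyls stay on sp2 carbons, so all four substituents favour one 1,4-diene, and kinetic α-protonation of 3 creates C10 (racemic at this stage).

Step 3
Reactants: 4 (±)-3-methoxy-2,6-dimethylcyclohexa-2,5-diene-1-carboxylic acid; 5 1-phenylethylamine (enantiomer chosen for the configuration of 7)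
Product: 7 (1S)-3-methoxy-2,6-dimethylcyclohexa-2,5-diene-1-carboxylic acid, via phenylethylammonium salt 6 (not isolated)
Conditions: 5 (0.55 equiv), EtOAc, two crystallisations; filter cake partitioned between Et2O and cold 10 % citric acid
Reagents that add atoms: none
Why: Classical resolution through diastereomeric salts fixes the absolute configuration of C10 (H α, C9 β), from which every later centre is relayed.

Step 4
Reactants: 7 (1S)-3-methoxy-2,6-dimethylcyclohexa-2,5-diene-1-carboxylic acid
Product: 8 S-ethyl (1S)-3-methoxy-2,6-dimethylcyclohexa-2,5-diene-1-carbothioate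
Conditions: EtSH, DCC, DMAP (5 mol %), CH2Cl2, 0 °C
Reagents that add atoms: ethanethiol, CCS
Why: Steglich thioesterification under almost neutral conditions leaves the acidic, doubly allylic C10–H and the enol ether untouched and turns C9 into a latent acyl donor.

Step 5
Reactants: 9 2-bromoprop-2-en-1-ol; 10 acrolein
Product: 11 (2E)-4-(hydroxymethyl)penta-2,4-dienal
Conditions: Pd(OAc)2 (3 mol %), n-Bu4NCl, NaHCO3, DMF, 40 °C
Reagents that add atoms: none
Why: A Jeffery–Heck vinylation of acrolein gives the β-substituted (E)-dienal by syn-insertion and syn-β-hydride elimination, which fixes the C3=C4 geometry.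

Step 6
Reactants: 11 (2E)-4-(hydroxymethyl)penta-2,4-dienal
Product: 12 (2E)-4-(acetoxymethyl)penta-2,4-dienal
Conditions: Ac2O, pyridine, CH2Cl2, 0 °C
Reagents that add atoms: acetic anhydride, CC(=O)OC(C)=O
Why: Simple O-acetylation installs the final 16-OAc before any sensitive functionality is present.

Step 7
Reactants: 8 S-ethyl (1S)-3-methoxy-2,6-dimethylcyclohexa-2,5-diene-1-carbothioate; 12 (2E)-4-(acetoxymethyl)penta-2,4-dienal
Product: 13 C1–C2 aldol (2S,10S; 15-Me β; C2 α): S-ethyl 9-thioester with 14-ketone, 2-OH, Δ11 and the C3–C5(=CH2)–C16OAc dienyl chain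
Conditions: 12 + TiCl4 (1.1 equiv), CH2Cl2, −78 °C, then 8; aqueous work-up
Reagents that add atoms: water, O
Why: In this Mukaiyama-type aldol of an alkyl enol ether the aldehyde attacks C1 anti to the β-C9 group (quaternary C1, C2 trans to C9), and titanium bridging the aldehyde oxygen and the enol-ether oxygen gives a chair Zimmerman–Traxler-like transition state with the dienyl group equatorial, which places 2-OH syn to C15.

Step 8
Reactants: 13 C1–C2 aldol
Product: 14 2,14-anti-diol (1R,2S,10S,14S; 14-OH α, axial)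
Conditions: Me4NBH(OAc)3, MeCN/AcOH, −30 °C
Reagents that add atoms: none
Why: In the Evans–Saksena reduction, boron bound to 2-OH delivers hydride intramolecularly to the hindered β face of C14, which gives the 1,3-anti diol and hence the axial 14α-OH.

Step 9
Reactants: 14 2,14-anti-diol
Product: 15 2,14,16-triacetate 9-thioester (1R,2S,10S,14S)
Conditions: Ac2O, Et3N, DMAP, CH2Cl2, rt
Reagents that add atoms: acetic anhydride, CC(=O)OC(C)=O
Why: DMAP-catalysed acetylation installs two acetates of the target and removes the γ-hydroxy group that could lactonise onto the thioester.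

Step 10
Reactants: 16 (E)-1-methoxybuta-1,3-diene
Product: 18 (1Z)-tributyl(1-methoxybuta-1,3-dien-1-yl)stannane (OMe trans to vinyl), via 1-lithio-1-methoxybutadiene 17 (not isolated)
Conditions: t-BuLi, THF, −78 to −40 °C; Bu3SnCl
Reagents that add atoms: tributyltin chloride, CCCC[Sn](Cl)(CCCC)CCCC
Why: Oxygen-directed α-vinylic lithiation of the enol ether and stannylation both proceed with retention, so tin ends up cis to the vinyl group.

Step 11
Reactants: 15 2,14,16-triacetate 9-thioester; 18 (1Z)-tributyl(1-methoxybuta-1,3-dien-1-yl)stannane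
Product: 19 C9 ketone bearing the 8-methoxy-dienyl group (C9 cis to C6 across C7=C8)
Conditions: Pd2(dba)3 (2.5 mol %), P(2-furyl)3, CuOP(O)Ph2 (1.5 equiv), THF, rt to 40 °C
Reagents that add atoms: none
Why: Liebeskind–Srogl ketone synthesis under neutral conditions forms C8–C9 with retention of alkene geometry, using a fast-transmetallating α-alkoxyvinylstannane and leaving the acetates intact.

Step 12
Reactants: 19 C9 ketone
Product: 20 (9S)-allylic alcohol
Conditions: NaBH4, CeCl3·7H2O, MeOH/THF, −78 °C; NaHCO3 quench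
Reagents that add atoms: none
Why: In this Luche 1,2-reduction under Felkin–Anh control, hydride attacks anti to the quaternary C1 with the C8 group next to H-10, which gives 9S, whereas addition of a carbon nucleophile to the C9 aldehyde would give the epimer.

Step 13
Reactants: 20 (9S)-allylic alcohol
Product: 21 2,9,14,16-tetraacetate dienol ether
Conditions: Ac2O, Et3N, DMAP, CH2Cl2, 0 °C
Reagents that add atoms: acetic anhydride, CC(=O)OC(C)=O
Why: Base-buffered acetylation completes the four acetates and does not hydrolyse the acid-labile dienol ether.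

Step 14
Reactants: 21 2,9,14,16-tetraacetate dienol ether
Product: 23 (7S)-7-hydroxy-8-ketone 11α,12α-epoxide, via bis-epoxide 22 (not isolated)
Conditions: DMDO (2.3 equiv, acetone), CH2Cl2, −78 to 0 °C; moist SiO2
Reagents that add atoms: dimethyldioxirane, CC1(C)OO1; water, O
Why: In this Rubottom-type oxidation plus alkene epoxidation the two most electron-rich alkenes react first; A1,3 strain (H-9 eclipsing C7=C8) exposes the enol-ether face anti to ring A (7S), and C11=C12 is attacked on the α face, away from the axial 15-Me and the C9 chain.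

Step 15
Reactants: 23 (7S)-7-hydroxy-8-ketone 11α,12α-epoxide
Product: 24 7-O-(2-bromopropanoyl) 8-ketone (mixture at CHBr)
Conditions: 2-bromopropanoyl bromide, pyridine, CH2Cl2, −20 °C
Reagents that add atoms: 2-bromopropanoyl bromide, CC(Br)C(=O)Br
Why: Fast O-acylation of the only free hydroxyl brings in C17–C19, and the CHBr centre is lost again in the next step.

Step 16
Reactants: 24 7-O-(2-bromopropanoyl) 8-ketone
Product: 26 seco-briarane lactone (1R,2S,7S,8S,9S,10S,11S,12R,14S,17R), via samarium(III) enolate 25 (not isolated)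
Conditions: SmI2 (2.2 equiv, slow addition), THF, −78 °C; pH 7 buffer
Reagents that add atoms: none
Why: In this SmI2-mediated intramolecular Reformatsky aldol the C–Br bond is reduced before the ketone, and five-membered ring closure puts the three carbon substituents (C6, C9, C18) all-trans on the lactone, which gives 8-OH cis to C6 and 18-Me trans to C9.

Step 17
Reactants: 26 seco-briarane lactone
Product: 27 target CNP0250433.1
Conditions: Hoveyda–Grubbs II (15 mol %), toluene (0.5 mM), 80 °C, Ar sparge
Reagents that add atoms: none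
Why: In this diene–ene ring-closing metathesis the catalyst loads on the C6 vinyl group and closes onto the 1,1-disubstituted diene terminus, with precedent for metathesis closure of bicyclo[8.4.0] systems; the ring forces C4 and C7 cis on C5=C6, and the preset C3=C4 (E) alkene and all stereocentres are untouched.

## Compound list

1 | 3-methoxy-2-methylbenzoic acid | COc1cccc(C(=O)O)c1C | starting material
2 | 3-methoxy-2,6-dimethylbenzoic acid | COc1ccc(C)c(C(=O)O)c1C | intermediate
3 | dilithium dienediolate (Birch dianion) | [Li+].[Li+].[O-]C([O-])=C1C(C)=CCC(OC)=C1C | intermediate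
4 | (±)-3-methoxy-2,6-dimethylcyclohexa-2,5-diene-1-carboxylic acid | OC(=O)C1C(C)=CCC(OC)=C1C | intermediate
5 | 1-phenylethylamine (one enantiomer; amine stereochemistry not shown here or in 6) | CC(N)c1ccccc1 | starting material
6 | 1-phenylethylammonium (1S)-carboxylate salt | CC([NH3+])c1ccccc1.[O-]C(=O)[C@H]1C(C)=CCC(OC)=C1C | intermediate
7 | (1S)-3-methoxy-2,6-dimethylcyclohexa-2,5-diene-1-carboxylic acid | OC(=O)[C@H]1C(C)=CCC(OC)=C1C | intermediate
8 | S-ethyl (1S)-3-methoxy-2,6-dimethylcyclohexa-2,5-diene-1-carbothioate | CCSC(=O)[C@H]1C(C)=CCC(OC)=C1C | intermediate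
9 | 2-bromoprop-2-en-1-ol | OCC(Br)=C | starting material
10 | acrolein | C=CC=O | starting material
11 | (2E)-4-(hydroxymethyl)penta-2,4-dienal | OCC(=C)/C=C/C=O | intermediate
12 | (2E)-4-(acetoxymethyl)penta-2,4-dienal | CC(=O)OCC(=C)/C=C/C=O | intermediate
13 | C1–C2 aldol (14-ketone, 2S-OH, 9-thioester) | CCSC(=O)[C@H]1C(C)=CCC(=O)[C@]1(C)[C@@H](O)/C=C/C(=C)COC(C)=O | intermediate
14 | 2,14-anti-diol | CCSC(=O)[C@H]1C(C)=CC[C@H](O)[C@]1(C)[C@@H](O)/C=C/C(=C)COC(C)=O | intermediate
15 | 2,14,16-triacetate 9-thioester | CCSC(=O)[C@H]1C(C)=CC[C@H](OC(C)=O)[C@]1(C)[C@@H](OC(C)=O)/C=C/C(=C)COC(C)=O | intermediate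
16 | (E)-1-methoxybuta-1,3-diene | CO/C=C/C=C | starting material
17 | 1-lithio-1-methoxybuta-1,3-diene (OMe trans to vinyl) | CO/C([Li])=C/C=C | intermediate
18 | (1Z)-tributyl(1-methoxybuta-1,3-dien-1-yl)stannane | CO/C(=C/C=C)[Sn](CCCC)(CCCC)CCCC | intermediate
19 | C9 ketone with 8-methoxydienyl group | C=C/C=C(/OC)\C(=O)[C@H]1C(C)=CC[C@H](OC(C)=O)[C@]1(C)[C@@H](OC(C)=O)/C=C/C(=C)COC(C)=O | intermediate
20 | (9S)-allylic alcohol | C=C/C=C(/OC)\[C@@H](O)[C@H]1C(C)=CC[C@H](OC(C)=O)[C@]1(C)[C@@H](OC(C)=O)/C=C/C(=C)COC(C)=O | intermediate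
21 | 2,9,14,16-tetraacetate dienol ether | C=C/C=C(/OC)\[C@@H](OC(C)=O)[C@H]1C(C)=CC[C@H](OC(C)=O)[C@]1(C)[C@@H](OC(C)=O)/C=C/C(=C)COC(C)=O | intermediate
22 | bis-epoxide (7,8-epoxy-8-methoxy; 11α,12α-epoxy) | C=C[C@@H]1O[C@]1(OC)[C@@H](OC(C)=O)[C@H]1[C@]2(C)O[C@@H]2C[C@H](OC(C)=O)[C@]1(C)[C@@H](OC(C)=O)/C=C/C(=C)COC(C)=O | intermediate
23 | (7S)-7-hydroxy-8-ketone 11α,12α-epoxide | C=C[C@H](O)C(=O)[C@@H](OC(C)=O)[C@H]1[C@]2(C)O[C@@H]2C[C@H](OC(C)=O)[C@]1(C)[C@@H](OC(C)=O)/C=C/C(=C)COC(C)=O | intermediate
24 | 7-O-(2-bromopropanoyl) 8-ketone | C=C[C@H](OC(=O)C(C)Br)C(=O)[C@@H](OC(C)=O)[C@H]1[C@]2(C)O[C@@H]2C[C@H](OC(C)=O)[C@]1(C)[C@@H](OC(C)=O)/C=C/C(=C)COC(C)=O | intermediate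
25 | samarium(III) ester enolate | C=C[C@H](OC(=CC)O[Sm](I)I)C(=O)[C@@H](OC(C)=O)[C@H]1[C@]2(C)O[C@@H]2C[C@H](OC(C)=O)[C@]1(C)[C@@H](OC(C)=O)/C=C/C(=C)COC(C)=O | intermediate
26 | seco-briarane lactone (C6 vinyl, C5 methylidene) | C=C[C@@H]1OC(=O)[C@H](C)[C@@]1(O)[C@@H](OC(C)=O)[C@H]1[C@]2(C)O[C@@H]2C[C@H](OC(C)=O)[C@]1(C)[C@@H](OC(C)=O)/C=C/C(=C)COC(C)=O | intermediate
27 | CNP0250433.1 | CC(=O)OCC1=C/[C@@H]2OC(=O)[C@H](C)[C@@]2(O)[C@@H](OC(C)=O)[C@H]2[C@]3(C)O[C@@H]3C[C@H](OC(C)=O)[C@]2(C)[C@@H](OC(C)=O)\C=C\1 | target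

## Step count and risks

- Total step count: 17.
- Longest linear sequence: 14 steps (steps 1–4, 7–9 and 11–17).

The three steps most likely to fail are steps 7, 11 and 17.

**Step 7.** The risks are control of C2, 1,2- versus conjugate addition, and formation of a quaternary centre.
- This fallback sets out from 8 and 12 and returns at 13.
- Aldehyde 12 is oxidised (NaClO2, NaH2PO4, 2-methylbut-2-ene) to (2E)-4-(acetoxymethyl)penta-2,4-dienoic acid F1.
- Ghosez's reagent converts this into (2E)-4-(acetoxymethyl)penta-2,4-dienoyl chloride F2.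
- Enol ether 8 is C-acylated with it (ZnCl2, CH2Cl2, −40 °C), again anti to C9, to give the non-enolisable 2,14-diketone F3.
- (R)-Me-CBS/catecholborane at −78 °C then reduces only the dienone carbonyl, so the reagent rather than an aldol transition state sets C2, and this delivers 13.

**Step 11.** The risks are the hindered thioester and Pd(0) in the presence of allylic acetates.
- This fallback sets out from 15 and 17 and returns at 19.
- Fukuyama reduction of 15 (Et3SiH, Pd/C, acetone) gives the C9 aldehyde F4.
- The organocerium reagent made from 17 and CeCl3 adds at −78 °C to give the C9 carbinol F5 as an epimer mixture, mainly the Felkin 9-epimer.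
- Dess–Martin oxidation erases that centre and gives ketone 19, which continues through the Felkin hydride reduction of step 12.

**Step 17.** The risk is forming a trisubstituted diene alkene inside a strained ten-membered ring next to the rigid lactone.
- This fallback sets out from 23 and returns at 27.
- The ring is closed before the lactone is built, while C8 is still sp2 and the chain is more flexible.
- Metathesis of 23 gives the macrocyclic acyloin F6.
- Acylation with 2-bromopropanoyl bromide gives the macrocyclic 2-bromopropanoate F7.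
- The SmI2 Reformatsky closure on the preformed ring then gives 27.

## Further compounds

F1 | step 7 | (2E)-4-(acetoxymethyl)penta-2,4-dienoic acid | CC(=O)OCC(=C)/C=C/C(=O)O
F2 | step 7 | (2E)-4-(acetoxymethyl)penta-2,4-dienoyl chloride | CC(=O)OCC(=C)/C=C/C(=O)Cl
F3 | step 7 | 2,14-diketone 9-thioester | CCSC(=O)[C@H]1C(C)=CCC(=O)[C@]1(C)C(=O)/C=C/C(=C)COC(C)=O
F4 | step 11 | C9 aldehyde triacetate | O=C[C@H]1C(C)=CC[C@H](OC(C)=O)[C@]1(C)[C@@H](OC(C)=O)/C=C/C(=C)COC(C)=O
F5 | step 11 | C9 carbinol (C9 epimers) | C=C/C=C(/OC)\C(O)[C@H]1C(C)=CC[C@H](OC(C)=O)[C@]1(C)[C@@H](OC(C)=O)/C=C/C(=C)COC(C)=O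
F6 | step 17 | macrocyclic (7S)-7-hydroxy-8-ketone | CC(=O)OCC1=C/[C@H](O)C(=O)[C@@H](OC(C)=O)[C@H]2[C@]3(C)O[C@@H]3C[C@H](OC(C)=O)[C@]2(C)[C@@H](OC(C)=O)\C=C\1
F7 | step 17 | macrocyclic 7-O-(2-bromopropanoyl) 8-ketone | CC(=O)OCC1=C/[C@H](OC(=O)C(C)Br)C(=O)[C@@H](OC(C)=O)[C@H]2[C@]3(C)O[C@@H]3C[C@H](OC(C)=O)[C@]2(C)[C@@H](OC(C)=O)\C=C\1
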